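**Retrosynthetic overview**
1. Target ⇐ desilylation/acetylation ⇐ macrocycle 29; the ten-membered ring is closed last by ring-closing metathesis at C5=C6.
2. γ-Lactone (C8–C17 bond, C8 and C17 stereocentres) ⇐ intramolecular Reformatsky reaction on a C8/C9 diketone; C8–C9 bond ⇐ acylation of a dithiane dianion that carries C7.
3. C2–C3 bond ⇐ chelation-controlled Grignard addition to a C2 aldehyde.
4. Six-membered ring (formed first): key C1–C10 bond ⇐ hydrogen-atom-transfer radical addition of a lactol-bound tertiary radical to methyl 4-oxobut-2-enoate, then aldol condensation (C11=C12).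
5. Lactol ⇐ 2,3-dihydro-4H-pyran-4-one. Ring order: six-membered carbocycle, then lactone, then ten-membered ring.

Assumption: positions are cited in briarane numbering (C1 quaternary carbon, C2/C14 acetoxy carbons, C8 carbinol, C9 ketone, C10 ring-fusion CH, C17 lactone methine, C20 hydroxymethyl carbon); "core A" = (4S,4aS,5S,8aS)-6-{[tert-butyl(diphenyl)silyl]oxymethyl}-2,2,4a-trimethyl-4-(3-methylbut-3-en-1-yl)-4a,5,8,8a-tetrahydro-4H-1,3-benzodioxin-5-yl; the six starting materials are taken as commercial.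

**Step 1**
Reactants: 1 2,3-dihydro-4H-pyran-4-one
Product: 4 3-methylidene-2,3-dihydro-4H-pyran-4-one, via Mannich base 2 (not isolated), via methiodide 3 (not isolated)
Conditions: LiN(SiMe3)2, THF, −78 °C; Me2N=CH2+ I−; then MeI, CH2Cl2, rt; NaHCO3 aq
Reagents that add atoms: N,N-dimethylmethyleneiminium iodide (Eschenmoser's salt), C=[N+](C)C.[I-]
Why: Kinetic enolate formation at C3 (the only enolisable position), Mannich reaction, quaternisation and Hofmann-type elimination give the exocyclic enone (α-methylenation).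

**Step 2**
Reactants: 4 3-methylidene-2,3-dihydro-4H-pyran-4-one
Product: 5 (4S)-3-methylidene-3,4-dihydro-2H-pyran-4-ol
Conditions: (R)-2-methyl-CBS-oxazaborolidine (20 mol %), catecholborane, PhMe, −78 °C
Reagents that add atoms: none
Why: Corey–Bakshi–Shibata 1,2-reduction in which the α-branched alkenyl arm acts as the large group, so the (R)-catalyst gives the 4S alcohol (C14 of the target).

**Step 3**
Reactants: 5 (4S)-3-methylidene-3,4-dihydro-2H-pyran-4-ol
Product: 6 (4S)-5-methylideneoxane-2,4-diol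
Conditions: PPh3·HBr (5 mol %), THF/H2O 10:1, rt
Reagents that add atoms: water, O
Why: Acid-catalysed Markovnikov hydration of the cyclic enol ether (glycal to 2-deoxy-lactol) under conditions that avoid Ferrier rearrangement; the carbinol centre is untouched.

**Step 4**
Reactants: 6 (4S)-5-methylideneoxane-2,4-diol, 7 methyl (2E)-4-oxobut-2-enoate
Product: 9 methyl (1R,5S,6S)-2-formyl-5-hydroxy-6-(hydroxymethyl)-6-methylcyclohex-2-ene-1-carboxylate, via Giese adduct 8 (not isolated)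
Conditions: Fe(acac)3 (30 mol %), PhSiH3 (2.5 equiv), 7 (3 equiv), EtOH, 0 °C to rt; evaporate; then Bn2NH2+ CF3CO2− (30 mol %), PhMe, 50 °C
Reagents that add atoms: none
Why: Proposed new method: hydrogen-atom transfer from an iron hydride to the exocyclic alkene gives the tertiary oxanyl radical at C1, which adds to C2 of 7 (β to the more activating aldehyde) trans to the adjacent C14 hydroxyl with the bulky new substituent equatorial (trans rule for 2-substituted cyclohexyl radicals), setting C1; C10 forms in the same addition with the acceptor chain turned away from the ring hydroxyl (moderate selectivity expected; the 10-epimer, whose ester is cis to the hydroxymethyl group, lactonises and is removed); the ammonium salt then condenses the enamine of the free aldehyde onto the lactol carbon (intramolecular aldol condensation) to close the six-membered ring and free the C2 hydroxyl; closest known types are the Baran HAT–Giese olefin coupling and the Pronin radical–polar crossover annulation.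

**Step 5**
Reactants: 9 methyl (1R,5S,6S)-2-formyl-5-hydroxy-6-(hydroxymethyl)-6-methylcyclohex-2-ene-1-carboxylate
Product: 10 methyl (1S,5S,6S)-5-hydroxy-2,6-bis(hydroxymethyl)-6-methylcyclohex-2-ene-1-carboxylate
Conditions: NaBH4, CeCl3·7H2O, MeOH, −78 °C
Reagents that add atoms: none
Why: Luche 1,2-reduction of the enal; the ester and all stereocentres are untouched (the C10 descriptor changes only by priority).

**Step 6**
Reactants: 10 methyl (1S,5S,6S)-5-hydroxy-2,6-bis(hydroxymethyl)-6-methylcyclohex-2-ene-1-carboxylate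
Product: 11 methyl (1S,5S,6S)-2-{[tert-butyl(diphenyl)silyl]oxymethyl}-5-hydroxy-6-(hydroxymethyl)-6-methylcyclohex-2-ene-1-carboxylate
Conditions: TBDPSCl (1.05 equiv), imidazole, CH2Cl2, −20 °C
Reagents that add atoms: tert-butyl(chloro)diphenylsilane, CC(C)(C)[Si](Cl)(c1ccccc1)c1ccccc1
Why: Selective silylation of the unhindered allylic primary alcohol (C20) over the neopentyl primary and the secondary alcohol by the bulky chlorosilane.

**Step 7**
Reactants: 11 methyl (1S,5S,6S)-2-{[tert-butyl(diphenyl)silyl]oxymethyl}-5-hydroxy-6-(hydroxymethyl)-6-methylcyclohex-2-ene-1-carboxylate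
Product: 12 methyl (1S,5S,6R)-2-{[tert-butyl(diphenyl)silyl]oxymethyl}-6-formyl-5-hydroxy-6-methylcyclohex-2-ene-1-carboxylate
Conditions: TEMPO (10 mol %), PhI(OAc)2, CH2Cl2, rt
Reagents that add atoms: none
Why: Piancatelli TEMPO/PhI(OAc)2 oxidation, selective for the primary over the secondary alcohol; the α-quaternary aldehyde cannot enolise.

**Step 8**
Reactants: 12 methyl (1S,5S,6R)-2-{[tert-butyl(diphenyl)silyl]oxymethyl}-6-formyl-5-hydroxy-6-methylcyclohex-2-ene-1-carboxylate, 13 4-bromo-2-methylbut-1-ene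
Product: 15 methyl (1S,5S,6S)-2-{[tert-butyl(diphenyl)silyl]oxymethyl}-5-hydroxy-6-[(1S)-1-hydroxy-4-methylpent-4-en-1-yl]-6-methylcyclohex-2-ene-1-carboxylate, via Grignard reagent 14 (not isolated)
Conditions: 13, Mg, THF, rt; then 12 (4 equiv of 14), THF, −78 to −40 °C; NH4Cl aq
Reagents that add atoms: none
Why: Chelation-controlled Grignard addition (Cram chelate, 1,3-anti): the C14 magnesium alkoxide and the aldehyde form a six-membered chelate fused to the ring and the nucleophile adds from the face away from the carbocycle, giving the 2S carbinol; the hindered ester does not react at low temperature.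

**Step 9**
Reactants: 15 methyl (1S,5S,6S)-2-{[tert-butyl(diphenyl)silyl]oxymethyl}-5-hydroxy-6-[(1S)-1-hydroxy-4-methylpent-4-en-1-yl]-6-methylcyclohex-2-ene-1-carboxylate
Product: 16 methyl (4S,4aS,5S,8aS)-6-{[tert-butyl(diphenyl)silyl]oxymethyl}-2,2,4a-trimethyl-4-(3-methylbut-3-en-1-yl)-4a,5,8,8a-tetrahydro-4H-1,3-benzodioxine-5-carboxylate
Conditions: Me2C(OMe)2, PPTS, CH2Cl2, rt
Reagents that add atoms: 2,2-dimethoxypropane, COC(C)(C)OC
Why: Acid-catalysed transketalisation protects the anti-1,3-diol (O2/O14) as the acetonide for the organolithium and acylation steps.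

**Step 10**
Reactants: 17 1,3-dithiane, 18 prop-2-enal
Product: 20 rac-1-(1,3-dithian-2-yl)prop-2-en-1-ol, via 2-lithio-1,3-dithiane 19 (not isolated)
Conditions: n-BuLi, THF, −30 °C; then 18, −78 °C; NH4Cl aq
Reagents that add atoms: none
Why: Corey–Seebach umpolung: the lithiated dithiane adds 1,2 to acrolein, giving C6–C8 with C8 as a masked ketone.

**Step 11**
Reactants: 20 rac-1-(1,3-dithian-2-yl)prop-2-en-1-ol
Product: 21 (1S)-1-(1,3-dithian-2-yl)prop-2-en-1-ol
Conditions: Burkholderia cepacia lipase (Amano PS), vinyl acetate, t-BuOMe, 30 °C, stopped at ca. 52% conversion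
Reagents that add atoms: none
Why: Lipase kinetic resolution (Kazlauskas rule: large dithianyl, medium vinyl): the R alcohol is acetylated and the S alcohol (C7 of the target) is recovered.

**Step 12**
Reactants: 16 methyl (4S,4aS,5S,8aS)-6-{[tert-butyl(diphenyl)silyl]oxymethyl}-2,2,4a-trimethyl-4-(3-methylbut-3-en-1-yl)-4a,5,8,8a-tetrahydro-4H-1,3-benzodioxine-5-carboxylate, 21 (1S)-1-(1,3-dithian-2-yl)prop-2-en-1-ol
Product: 23 (core A){2-[(1S)-1-hydroxyprop-2-en-1-yl]-1,3-dithian-2-yl}methanone, via dilithio dianion 22 (not isolated)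
Conditions: 21 (3 equiv), n-BuLi (6 equiv), THF, −30 °C; then 16, −78 to −40 °C; AcOH, −78 °C
Reagents that add atoms: none
Why: Acylation of a sulfur-stabilised carbanion (Corey–Seebach): the O,C-dianion cannot β-eliminate, adds once to the methyl ester (C8–C9 bond) and the hindered ketone does not react further; the cold acidic quench prevents retro-aldol loss of acrolein, and C7 comes unchanged from 21.

**Step 13**
Reactants: 23 (core A){2-[(1S)-1-hydroxyprop-2-en-1-yl]-1,3-dithian-2-yl}methanone, 24 2-bromopropanoyl bromide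
Product: 25 (1S)-1-[2-(core A-carbonyl)-1,3-dithian-2-yl]prop-2-en-1-yl 2-bromopropanoate
Conditions: pyridine, DMAP (cat.), CH2Cl2, −20 °C
Reagents that add atoms: none
Why: Esterification of the only free hydroxyl (O7) brings in C17–C19; the bromide-bearing carbon is planarised in step 15, so the racemic acyl bromide is used.

**Step 14**
Reactants: 25 (1S)-1-[2-(core A-carbonyl)-1,3-dithian-2-yl]prop-2-en-1-yl 2-bromopropanoate
Product: 26 (3S)-1-(core A)-1,2-dioxopent-4-en-3-yl 2-bromopropanoate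
Conditions: Dess–Martin periodinane, MeCN/CH2Cl2/H2O 8:1:1, rt; used at once
Reagents that add atoms: water, O
Why: Oxidative dethioacetalisation with Dess–Martin periodinane in wet solvent (S-oxidation, then hydrolysis) unmasks the C8 ketone; esters, acetonide, silyl ether and alkenes are inert.

**Step 15**
Reactants: 26 (3S)-1-(core A)-1,2-dioxopent-4-en-3-yl 2-bromopropanoate
Product: 28 (3R,4S,5S)-4-(core A-carbonyl)-5-ethenyl-4-hydroxy-3-methyloxolan-2-one, via zinc enolate 27 (not isolated)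
Conditions: Zn (activated), THF, 0 °C to rt; NH4Cl aq
Reagents that add atoms: none
Why: Intramolecular Reformatsky reaction: the zinc enolate adds to the adjacent C8 ketone (five-membered closure, C9 is more hindered) with the bulky C9 acyl group trans to both the vinyl and the new methyl group, setting C8 (S) and C17 (R); a C17 epimer would equilibrate to this methyl-trans-to-acyl isomer with mild base.

**Step 16**
Reactants: 28 (3R,4S,5S)-4-(core A-carbonyl)-5-ethenyl-4-hydroxy-3-methyloxolan-2-one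
Product: 29 (1S,2S,5Z,7S,8S,10S,14S,17R)-20-[tert-butyl(diphenyl)silyloxy]-8-hydroxy-2,14-(propane-2,2-diyldioxy)-9-oxobriara-5,11-dien-18,7-olide
Conditions: second-generation Grubbs catalyst (10 mol %), PhMe, 1 mM, 80 °C
Reagents that add atoms: none
Why: Ring-closing metathesis of the C7 vinyl group with the isopropenyl group closes the ten-membered ring; the ring accommodates only the Z trisubstituted alkene.

**Step 17**
Reactants: 29 (1S,2S,5Z,7S,8S,10S,14S,17R)-20-[tert-butyl(diphenyl)silyloxy]-8-hydroxy-2,14-(propane-2,2-diyldioxy)-9-oxobriara-5,11-dien-18,7-olide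
Product: 30 (1S,2S,5Z,7S,8S,10S,14S,17R)-20-[tert-butyl(diphenyl)silyloxy]-2,8,14-trihydroxy-9-oxobriara-5,11-dien-18,7-olide
Conditions: AcOH/THF/H2O 3:1:1, 40 °C
Reagents that add atoms: none
Why: Acid hydrolysis of the acetonide; the silyl ether, lactone and tertiary ketol survive.

**Step 18**
Reactants: 30 (1S,2S,5Z,7S,8S,10S,14S,17R)-20-[tert-butyl(diphenyl)silyloxy]-2,8,14-trihydroxy-9-oxobriara-5,11-dien-18,7-olide
Product: 31 (1S,2S,5Z,7S,8S,10S,14S,17R)-2,14-diacetoxy-20-[tert-butyl(diphenyl)silyloxy]-8-hydroxy-9-oxobriara-5,11-dien-18,7-olide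
Conditions: Ac2O, pyridine, DMAP (cat.), CH2Cl2, 0 °C to rt
Reagents that add atoms: acetic anhydride, CC(=O)OC(C)=O
Why: DMAP-catalysed acetylation of the two secondary alcohols; the hindered tertiary C8 hydroxyl is not acylated.

**Step 19**
Reactants: 31 (1S,2S,5Z,7S,8S,10S,14S,17R)-2,14-diacetoxy-20-[tert-butyl(diphenyl)silyloxy]-8-hydroxy-9-oxobriara-5,11-dien-18,7-olide
Product: 32 (1S,2S,5Z,7S,8S,10S,14S,17R)-2,14-diacetoxy-8,20-dihydroxy-9-oxobriara-5,11-dien-18,7-olide (CNP0140109.1)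
Conditions: HF·pyridine, THF, 0 °C to rt
Reagents that add atoms: none
Why: Fluoride desilylation of the primary silyl ether under buffered acidic conditions that leave the acetates, the lactone and the α-ketol intact.

**Compound list**
1 | 2,3-dihydro-4H-pyran-4-one | O=C1CCOC=C1 | starting material
2 | 3-[(dimethylamino)methyl]-2,3-dihydro-4H-pyran-4-one (racemic Mannich base) | CN(C)CC1COC=CC1=O | intermediate
3 | trimethyl[(4-oxo-3,4-dihydro-2H-pyran-3-yl)methyl]ammonium iodide | C[N+](C)(C)CC1COC=CC1=O.[I-] | intermediate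
4 | 3-methylidene-2,3-dihydro-4H-pyran-4-one | C=C1COC=CC1=O | intermediate
5 | (4S)-3-methylidene-3,4-dihydro-2H-pyran-4-ol | C=C1COC=C[C@@H]1O | intermediate
6 | (4S)-5-methylideneoxane-2,4-diol (lactol, both anomers) | C=C1COC(O)C[C@@H]1O | intermediate
7 | methyl (2E)-4-oxobut-2-enoate | COC(=O)/C=C/C=O | starting material
8 | methyl (2S)-2-[(3S,4S)-4,6-dihydroxy-3-methyloxan-3-yl]-4-oxobutanoate | O=CC[C@H](C(=O)OC)[C@@]1(C)COC(O)C[C@@H]1O | intermediate
9 | methyl (1R,5S,6S)-2-formyl-5-hydroxy-6-(hydroxymethyl)-6-methylcyclohex-2-ene-1-carboxylate | O[C@H]1CC=C(C=O)[C@H](C(=O)OC)[C@@]1(C)CO | intermediate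
10 | methyl (1S,5S,6S)-5-hydroxy-2,6-bis(hydroxymethyl)-6-methylcyclohex-2-ene-1-carboxylate | O[C@H]1CC=C(CO)[C@H](C(=O)OC)[C@@]1(C)CO | intermediate
11 | methyl (1S,5S,6S)-2-{[tert-butyl(diphenyl)silyl]oxymethyl}-5-hydroxy-6-(hydroxymethyl)-6-methylcyclohex-2-ene-1-carboxylate | O[C@H]1CC=C(CO[Si](c2ccccc2)(c2ccccc2)C(C)(C)C)[C@H](C(=O)OC)[C@@]1(C)CO | intermediate
12 | methyl (1S,5S,6R)-2-{[tert-butyl(diphenyl)silyl]oxymethyl}-6-formyl-5-hydroxy-6-methylcyclohex-2-ene-1-carboxylate | O[C@H]1CC=C(CO[Si](c2ccccc2)(c2ccccc2)C(C)(C)C)[C@H](C(=O)OC)[C@@]1(C)C=O | intermediate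
13 | 4-bromo-2-methylbut-1-ene | C=C(C)CCBr | starting material
14 | (3-methylbut-3-en-1-yl)magnesium bromide | C=C(C)CC[Mg]Br | intermediate
15 | methyl (1S,5S,6S)-2-{[tert-butyl(diphenyl)silyl]oxymethyl}-5-hydroxy-6-[(1S)-1-hydroxy-4-methylpent-4-en-1-yl]-6-methylcyclohex-2-ene-1-carboxylate | O[C@H]1CC=C(CO[Si](c2ccccc2)(c2ccccc2)C(C)(C)C)[C@H](C(=O)OC)[C@@]1(C)[C@@H](O)CCC(C)=C | intermediate
16 | methyl (4S,4aS,5S,8aS)-6-{[tert-butyl(diphenyl)silyl]oxymethyl}-2,2,4a-trimethyl-4-(3-methylbut-3-en-1-yl)-4a,5,8,8a-tetrahydro-4H-1,3-benzodioxine-5-carboxylate (methyl ester of core A) | CC1(C)O[C@H]2CC=C(CO[Si](c3ccccc3)(c3ccccc3)C(C)(C)C)[C@H](C(=O)OC)[C@@]2(C)[C@H](CCC(C)=C)O1 | intermediate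
17 | 1,3-dithiane | C1CSCSC1 | starting material
18 | prop-2-enal (acrolein) | C=CC=O | starting material
19 | 2-lithio-1,3-dithiane | [Li]C1SCCCS1 | intermediate
20 | rac-1-(1,3-dithian-2-yl)prop-2-en-1-ol | C=CC(O)C1SCCCS1 | intermediate
21 | (1S)-1-(1,3-dithian-2-yl)prop-2-en-1-ol | C=C[C@H](O)C1SCCCS1 | intermediate
22 | dilithium O,C-dianion of 21 | C=C[C@H]([O-])[C-]1SCCCS1.[Li+].[Li+] | intermediate
23 | (core A){2-[(1S)-1-hydroxyprop-2-en-1-yl]-1,3-dithian-2-yl}methanone | CC1(C)O[C@H]2CC=C(CO[Si](c3ccccc3)(c3ccccc3)C(C)(C)C)[C@H](C(=O)C3(SCCCS3)[C@@H](O)C=C)[C@@]2(C)[C@H](CCC(C)=C)O1 | intermediate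
24 | 2-bromopropanoyl bromide (racemic) | CC(Br)C(Br)=O | starting material
25 | (1S)-1-[2-(core A-carbonyl)-1,3-dithian-2-yl]prop-2-en-1-yl 2-bromopropanoate (both bromide epimers) | CC1(C)O[C@H]2CC=C(CO[Si](c3ccccc3)(c3ccccc3)C(C)(C)C)[C@H](C(=O)C3(SCCCS3)[C@@H](OC(=O)C(C)Br)C=C)[C@@]2(C)[C@H](CCC(C)=C)O1 | intermediate
26 | (3S)-1-(core A)-1,2-dioxopent-4-en-3-yl 2-bromopropanoate | CC1(C)O[C@H]2CC=C(CO[Si](c3ccccc3)(c3ccccc3)C(C)(C)C)[C@H](C(=O)C(=O)[C@@H](OC(=O)C(C)Br)C=C)[C@@]2(C)[C@H](CCC(C)=C)O1 | intermediate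
27 | bromozinc Reformatsky reagent (C-bound enolate) of 26 | CC1(C)O[C@H]2CC=C(CO[Si](c3ccccc3)(c3ccccc3)C(C)(C)C)[C@H](C(=O)C(=O)[C@@H](OC(=O)C(C)[Zn]Br)C=C)[C@@]2(C)[C@H](CCC(C)=C)O1 | intermediate
28 | (3R,4S,5S)-4-(core A-carbonyl)-5-ethenyl-4-hydroxy-3-methyloxolan-2-one | CC1(C)O[C@H]2CC=C(CO[Si](c3ccccc3)(c3ccccc3)C(C)(C)C)[C@H](C(=O)[C@@]3(O)[C@H](C=C)OC(=O)[C@@H]3C)[C@@]2(C)[C@H](CCC(C)=C)O1 | intermediate
29 | (1S,2S,5Z,7S,8S,10S,14S,17R)-20-[tert-butyl(diphenyl)silyloxy]-8-hydroxy-2,14-(propane-2,2-diyldioxy)-9-oxobriara-5,11-dien-18,7-olide | CC1(C)O[C@H]2CC=C(CO[Si](c5ccccc5)(c6ccccc6)C(C)(C)C)[C@@H]3C(=O)[C@@]4(O)[C@H](/C=C(/C)CC[C@H](O1)[C@]32C)OC(=O)[C@@H]4C | intermediate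
30 | (1S,2S,5Z,7S,8S,10S,14S,17R)-20-[tert-butyl(diphenyl)silyloxy]-2,8,14-trihydroxy-9-oxobriara-5,11-dien-18,7-olide | O[C@H]1CC=C(CO[Si](c4ccccc4)(c5ccccc5)C(C)(C)C)[C@@H]2C(=O)[C@@]3(O)[C@H](/C=C(/C)CC[C@H](O)[C@]21C)OC(=O)[C@@H]3C | intermediate
31 | (1S,2S,5Z,7S,8S,10S,14S,17R)-2,14-diacetoxy-20-[tert-butyl(diphenyl)silyloxy]-8-hydroxy-9-oxobriara-5,11-dien-18,7-olide | CC(=O)O[C@H]1CC=C(CO[Si](c4ccccc4)(c5ccccc5)C(C)(C)C)[C@@H]2C(=O)[C@@]3(O)[C@H](/C=C(/C)CC[C@H](OC(C)=O)[C@]21C)OC(=O)[C@@H]3C | intermediate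
32 | (1S,2S,5Z,7S,8S,10S,14S,17R)-2,14-diacetoxy-8,20-dihydroxy-9-oxobriara-5,11-dien-18,7-olide (CNP0140109.1) | CC(=O)O[C@H]1CC=C(CO)[C@@H]2C(=O)[C@@]3(O)[C@H](/C=C(/C)CC[C@H](OC(C)=O)[C@]21C)OC(=O)[C@@H]3C | target

**Step count**
Total: 19 steps. Longest linear sequence: 17 steps (steps 1–9 and 12–19); steps 10–11 make the dithiane fragment.

**Steps most likely to fail, with fallbacks**

Step 4 (radical addition/aldol condensation). Risks are the face selectivity at C1, the unselective formation of C10, the regiochemistry on 7, and interference by the free lactol. The fallback separates the radical step from the ring closure. It sets out from 5: PPh3·HBr in methanol gives the locked methyl glycoside (4S)-2-methoxy-5-methylideneoxan-4-ol F1. The same Fe(acac)3/PhSiH3 addition to 7 is run on this acetal, and the adduct methyl (2S)-2-[(3S,4S)-4-hydroxy-6-methoxy-3-methyloxan-3-yl]-4-oxobutanoate F2 is isolated and purified. Aqueous CF3CO2H then ionises the acetal to the oxocarbenium ion, which is captured by the enol of the free aldehyde (Prins-type aldol); the bridged ether eliminates and the route is rejoined at 9.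

Step 12 (acylation of a hindered, enolisable ester by a hindered dianion). The fallback replaces acyl substitution by carbonyl addition plus oxidation. It sets out from 16: i-Bu2AlH (CH2Cl2, −78 °C) gives core A-carbaldehyde F3. Dianion 22 adds to it to give the diol (core A){2-[(1S)-1-hydroxyprop-2-en-1-yl]-1,3-dithian-2-yl}methanol F4 (C9 epimers). The less hindered allylic C7 hydroxyl is esterified with 24 to give the mono-ester (1S)-1-{2-[(core A)(hydroxy)methyl]-1,3-dithian-2-yl}prop-2-en-1-yl 2-bromopropanoate F5. Anhydrous Dess–Martin oxidation of the remaining C9 carbinol rejoins the route at 25.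

Step 16 (metathesis to a trisubstituted alkene in a ten-membered ring next to the rigid lactone). The fallback closes the carbocycle before the lactone. It sets out from 25: ring-closing metathesis of this more flexible seco compound (second-generation Hoveyda–Grubbs catalyst, PhMe, 80 °C, high dilution) gives the macrocyclic dithiane (1S,2S,5Z,7S,10S,14S)-7-(2-bromopropanoyloxy)-20-[tert-butyl(diphenyl)silyloxy]-2,14-(propane-2,2-diyldioxy)-8,8-(propane-1,3-diyldisulfanyl)-17,18,19-trinorbriara-5,11-dien-9-one F6. Wet Dess–Martin periodinane gives the macrocyclic diketone (1S,2S,5Z,7S,10S,14S)-7-(2-bromopropanoyloxy)-20-[tert-butyl(diphenyl)silyloxy]-2,14-(propane-2,2-diyldioxy)-17,18,19-trinorbriara-5,11-diene-8,9-dione F7. The zinc Reformatsky closure then builds the lactone on the preformed ring and rejoins the route at 29.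

**Further compounds**
F1 | step 4 | (4S)-2-methoxy-5-methylideneoxan-4-ol | C=C1COC(OC)C[C@@H]1O
F2 | step 4 | methyl (2S)-2-[(3S,4S)-4-hydroxy-6-methoxy-3-methyloxan-3-yl]-4-oxobutanoate | O=CC[C@H](C(=O)OC)[C@@]1(C)COC(OC)C[C@@H]1O
F3 | step 12 | core A-carbaldehyde, (4S,4aS,5S,8aS)-6-{[tert-butyl(diphenyl)silyl]oxymethyl}-2,2,4a-trimethyl-4-(3-methylbut-3-en-1-yl)-4a,5,8,8a-tetrahydro-4H-1,3-benzodioxine-5-carbaldehyde | CC1(C)O[C@H]2CC=C(CO[Si](c3ccccc3)(c3ccccc3)C(C)(C)C)[C@H](C=O)[C@@]2(C)[C@H](CCC(C)=C)O1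
F4 | step 12 | (core A){2-[(1S)-1-hydroxyprop-2-en-1-yl]-1,3-dithian-2-yl}methanol | CC1(C)O[C@H]2CC=C(CO[Si](c3ccccc3)(c3ccccc3)C(C)(C)C)[C@H](C(O)C3(SCCCS3)[C@@H](O)C=C)[C@@]2(C)[C@H](CCC(C)=C)O1
F5 | step 12 | (1S)-1-{2-[(core A)(hydroxy)methyl]-1,3-dithian-2-yl}prop-2-en-1-yl 2-bromopropanoate | CC1(C)O[C@H]2CC=C(CO[Si](c3ccccc3)(c3ccccc3)C(C)(C)C)[C@H](C(O)C3(SCCCS3)[C@@H](OC(=O)C(C)Br)C=C)[C@@]2(C)[C@H](CCC(C)=C)O1
F6 | step 16 | (1S,2S,5Z,7S,10S,14S)-7-(2-bromopropanoyloxy)-20-[tert-butyl(diphenyl)silyloxy]-2,14-(propane-2,2-diyldioxy)-8,8-(propane-1,3-diyldisulfanyl)-17,18,19-trinorbriara-5,11-dien-9-one | CC1(C)O[C@H]2CC=C(CO[Si](c5ccccc5)(c6ccccc6)C(C)(C)C)[C@@H]3C(=O)C4(SCCCS4)[C@H](/C=C(/C)CC[C@H](O1)[C@]32C)OC(=O)C(C)Br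
F7 | step 16 | (1S,2S,5Z,7S,10S,14S)-7-(2-bromopropanoyloxy)-20-[tert-butyl(diphenyl)silyloxy]-2,14-(propane-2,2-diyldioxy)-17,18,19-trinorbriara-5,11-diene-8,9-dione | CC1(C)O[C@H]2CC=C(CO[Si](c5ccccc5)(c6ccccc6)C(C)(C)C)[C@@H]3C(=O)C(=O)[C@H](/C=C(/C)CC[C@H](O1)[C@]32C)OC(=O)C(C)Br
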